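The O1–C2 bond of ring C is the disconnection on which everything rests. Ring B is a 2′,5′-dihydroxyphenyl group whose C2′ oxygen sits ortho to C1′, the carbon bearing C2. At the benzoquinone oxidation level the C2 methylene becomes vinylogously acidic, so a mild base should turn it into an o-quinone methide that the C8a phenol of ring A captures. One redox-neutral operation thus closes ring C, sets C2 trans to the chiral-pool C3 carbinol and hands back ring B as the free hydroquinone. The precursor is an (R)-2-hydroxy-3-(1,4-benzoquinon-2-yl)propanoyl arene with a free C8a hydroxyl, MOM ethers at O5 and O7, the C6 methoxy and the C8 prenyl group.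

Key step: step 14

Remark: flavanone numbering (O1, C2, C3, C4, C4a, C5–C8, C8a, ring B primed) is used also for open-chain compounds; the THP (oxan-2-yl) acetal carbon is an inconsequential stereocentre, so THP-bearing compounds are carried as epimer mixtures and their SMILES leave it open.

Step 1
Reactants: 1 methyl 3,5-dihydroxy-4-methoxybenzoate
Product: 2 methyl 4-methoxy-3,5-bis(methoxymethoxy)benzoate
Conditions: MOMCl (2.5 equiv), i-Pr2NEt (3 equiv), CH2Cl2, 0 °C → rt
Reagents that add atoms: chloromethyl methyl ether, COCCl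
Why: Both phenols are alkylated by the chloromethyl ether under amine base (Williamson-type acetal protection), giving base-stable MOM ethers that later act as ortho-directing groups while the ester is untouched.

Step 2
Reactants: 2 methyl 4-methoxy-3,5-bis(methoxymethoxy)benzoate
Product: 3 [4-methoxy-3,5-bis(methoxymethoxy)phenyl]methanol
Conditions: LiAlH4, THF, 0 °C; Fieser work-up (H2O, aq. NaOH)
Reagents that add atoms: none
Why: LiAlH4 reduces the aryl ester to the benzylic alcohol (hydride reduction) and leaves the MOM acetals, which are inert to hydride and base, intact.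

Step 3
Reactants: 3 [4-methoxy-3,5-bis(methoxymethoxy)phenyl]methanol
Product: 4 4-methoxy-3,5-bis(methoxymethoxy)benzaldehyde
Conditions: activated MnO2 (excess), CH2Cl2, rt
Reagents that add atoms: none
Why: Activated MnO2 oxidises the benzylic alcohol selectively to the aldehyde (heterogeneous benzylic oxidation) without over-oxidation to the acid.

Step 4
Reactants: 4 4-methoxy-3,5-bis(methoxymethoxy)benzaldehyde
Product: 6 4-methoxy-3,5-bis(methoxymethoxy)phenol, via aryl formate 5 (not isolated)
Conditions: mCPBA (1.3 equiv), CH2Cl2, 0 °C → rt; then K2CO3 (cat.), MeOH, rt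
Reagents that add atoms: mCPBA (3-chloroperoxybenzoic acid), O=C(OO)c1cccc(Cl)c1
Why: Baeyer–Villiger oxidation of the electron-rich benzaldehyde proceeds with aryl migration, which the para methoxy group favours over hydride migration, and catalytic methanolysis of the formate frees the phenol that becomes O1, so the former carboxyl position of ring A now carries its fourth oxygen.

Step 5
Reactants: 6 4-methoxy-3,5-bis(methoxymethoxy)phenol
Product: 7 2-[4-methoxy-3,5-bis(methoxymethoxy)phenoxy]oxane
Conditions: 3,4-dihydro-2H-pyran (1.5 equiv), PPTS (cat.), CH2Cl2, rt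
Reagents that add atoms: 3,4-dihydro-2H-pyran, C1=COCCC1
Why: Acid-catalysed addition of the phenol to dihydropyran (acetalisation) masks the future O1 as a THP ether, which directs ortho-lithiation like a MOM ether but is cleaved by far weaker acid, so that O1 alone can be freed later.

Step 6
Reactants: 7 2-[4-methoxy-3,5-bis(methoxymethoxy)phenoxy]oxane; 8 prenyl bromide (1-bromo-3-methylbut-2-ene)
Product: 10 2-[4-methoxy-3,5-bis(methoxymethoxy)-2-(3-methylbut-2-en-1-yl)phenoxy]oxane, via aryllithium 9 (not isolated)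
Conditions: n-BuLi (1.1 equiv), THF, 0 °C, 1 h; then 8, −78 °C → rt
Reagents that add atoms: none
Why: Directed ortho-metalation removes one of the two equivalent ring hydrogens, each flanked by the THP and a MOM ether, and the aryllithium is alkylated by prenyl bromide in an SN2 reaction at the primary carbon, which installs the C8 prenyl group.

Step 7
Reactants: 11 bromohydroquinone (2-bromobenzene-1,4-diol)
Product: 12 2-bromo-1,4-bis(tert-butyldimethylsilyloxy)benzene
Conditions: TBSCl (2.4 equiv), imidazole (5 equiv), DMF, rt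
Reagents that add atoms: tert-butyldimethylsilyl chloride, CC(C)(C)[Si](C)(C)Cl
Why: Imidazole-mediated silylation protects both ring B phenols as TBS ethers, which tolerate organomagnesium chemistry and are later removed by fluoride without touching the MOM ethers.

Step 8
Reactants: 12 2-bromo-1,4-bis(tert-butyldimethylsilyloxy)benzene; 13 methyl (R)-glycidate (methyl (2R)-oxirane-2-carboxylate)
Product: 15 methyl (2R)-3-[2,5-bis(tert-butyldimethylsilyloxy)phenyl]-2-hydroxypropanoate, via Grignard reagent 14 (not isolated)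
Conditions: Mg turnings (1,2-dibromoethane activation), THF, 50 °C; then CuI (10 mol %), −40 °C; 13 (0.75 equiv), −40 → −20 °C; aq. NH4Cl
Reagents that add atoms: none
Why: Magnesium insertion gives the aryl Grignard reagent (chosen over the aryllithium, which would suffer ortho O-to-C silyl migration), and CuI-catalysed SN2 opening of the glycidate at its unsubstituted C3 is faster than ester addition at low temperature, so the untouched C2 stereocentre of 13 becomes the (R)-carbinol that is C3 of the target.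

Step 9
Reactants: 15 methyl (2R)-3-[2,5-bis(tert-butyldimethylsilyloxy)phenyl]-2-hydroxypropanoate
Product: 16 methyl (2R)-2-(tert-butyldimethylsilyloxy)-3-[2,5-bis(tert-butyldimethylsilyloxy)phenyl]propanoate
Conditions: TBSCl (1.5 equiv), imidazole (3 equiv), DMF, rt
Reagents that add atoms: tert-butyldimethylsilyl chloride, CC(C)(C)[Si](C)(C)Cl
Why: Silylation of the secondary alcohol protects the future C3 hydroxyl against the organometallic reagents of steps 10 and 11 in a group that later leaves together with the ring B silyl ethers.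

Step 10
Reactants: 16 methyl (2R)-2-(tert-butyldimethylsilyloxy)-3-[2,5-bis(tert-butyldimethylsilyloxy)phenyl]propanoate
Product: 17 (2R)-2-(tert-butyldimethylsilyloxy)-3-[2,5-bis(tert-butyldimethylsilyloxy)phenyl]-N-methoxy-N-methylpropanamide
Conditions: MeNH(OMe)·HCl (2 equiv), i-PrMgCl (4 equiv), THF, −20 → 0 °C
Reagents that add atoms: N,O-dimethylhydroxylamine hydrochloride, CNOC.Cl
Why: The chloromagnesium amide generated from N,O-dimethylhydroxylamine hydrochloride and i-PrMgCl converts the ester into the Weinreb amide by aminolysis at low temperature, conditions under which α-silyloxy esters do not epimerise.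

Step 11
Reactants: 10 2-[4-methoxy-3,5-bis(methoxymethoxy)-2-(3-methylbut-2-en-1-yl)phenoxy]oxane; 17 (2R)-2-(tert-butyldimethylsilyloxy)-3-[2,5-bis(tert-butyldimethylsilyloxy)phenyl]-N-methoxy-N-methylpropanamide
Product: 20 (2R)-2-(tert-butyldimethylsilyloxy)-3-[2,5-bis(tert-butyldimethylsilyloxy)phenyl]-1-[2-hydroxy-5-methoxy-4,6-bis(methoxymethoxy)-3-(3-methylbut-2-en-1-yl)phenyl]propan-1-one, via aryllithium 18 (not isolated), via THP-protected ketone 19 (not isolated)
Conditions: 10 (1.3 equiv), n-BuLi (1.2 equiv), THF, 0 °C, 1 h; then 17 (1.0 equiv), −78 → −20 °C; aq. NH4Cl; crude product in MeOH, PPTS (0.2 equiv), rt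
Reagents that add atoms: none
Why: Directed ortho-metalation at the only remaining ring hydrogen of 10, flanked by the THP and a MOM ether, gives an aryllithium whose addition to the Weinreb amide stops at the chelated tetrahedral intermediate (Weinreb ketone synthesis, no over-addition and no enolisation at C3), and PPTS in methanol then removes only the THP acetal by transacetalisation, the MOM and TBS ethers being stable to this weak acid.

Step 12
Reactants: 20 (2R)-2-(tert-butyldimethylsilyloxy)-3-[2,5-bis(tert-butyldimethylsilyloxy)phenyl]-1-[2-hydroxy-5-methoxy-4,6-bis(methoxymethoxy)-3-(3-methylbut-2-en-1-yl)phenyl]propan-1-one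
Product: 21 (2R)-3-(2,5-dihydroxyphenyl)-2-hydroxy-1-[2-hydroxy-5-methoxy-4,6-bis(methoxymethoxy)-3-(3-methylbut-2-en-1-yl)phenyl]propan-1-one
Conditions: TBAF (4 equiv), AcOH (4 equiv), THF, 0 °C → rt, argon
Reagents that add atoms: none
Why: Fluoride cleaves the two aryl and the one secondary TBS ether (desilylation), and buffering with AcOH keeps the medium near neutral so that the α-hydroxy ketone does not epimerise and the MOM ethers are untouched.

Step 13
Reactants: 21 (2R)-3-(2,5-dihydroxyphenyl)-2-hydroxy-1-[2-hydroxy-5-methoxy-4,6-bis(methoxymethoxy)-3-(3-methylbut-2-en-1-yl)phenyl]propan-1-one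
Product: 22 2-{(2R)-2-hydroxy-3-[2-hydroxy-5-methoxy-4,6-bis(methoxymethoxy)-3-(3-methylbut-2-en-1-yl)phenyl]-3-oxopropyl}cyclohexa-2,5-diene-1,4-dione
Conditions: Ag2O (1.1 equiv), Na2SO4, Et2O, rt, dark, 20 min; filtration through Celite
Reagents that add atoms: none
Why: Ag2O oxidises the ring B hydroquinone to the 1,4-benzoquinone (two-electron dehydrogenation) under anhydrous conditions, whereas ring A, whose hydrogen-bonded C8a phenol could be oxidised only with loss of the C6 methyl ether, is not attacked by this mild oxidant.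

Step 14
Reactants: 22 2-{(2R)-2-hydroxy-3-[2-hydroxy-5-methoxy-4,6-bis(methoxymethoxy)-3-(3-methylbut-2-en-1-yl)phenyl]-3-oxopropyl}cyclohexa-2,5-diene-1,4-dione
Product: 24 (2R,3R)-2-(2,5-dihydroxyphenyl)-3-hydroxy-6-methoxy-5,7-bis(methoxymethoxy)-8-(3-methylbut-2-en-1-yl)chroman-4-one, via o-quinone methide 23 (not isolated)
Conditions: Et3N (0.3 equiv), degassed MeCN (0.01 M), 0 °C → rt, argon, dark; then AcOH
Reagents that add atoms: none
Why: Et3N should remove a C2 proton of 22, which is vinylogously α to the C5′ carbonyl through C1′=C6′, and O-protonation gives the o-quinone methide 23 (C2=C1′, C2′=O), to which the C8a phenoxide adds at C2 so that ring B rearomatises as the hydroquinone. The closest known reaction type is the amine-induced tautomerisation of alkyl-1,4-quinones to o-quinone methides followed by capture of the exocyclic carbon by a tethered oxygen nucleophile, as in pyran and chromanol ring formation, together with the phenol-to-quinone-methide closure used to make flavans. Ring C closes in the 6-exo-trig mode, since the C2=C1′ bond lies outside the six-membered ring being formed. The new C2 stereocentre is governed by the (R)-C3 carbinol: a chair-like transition state with the ring B residue and the C3 hydroxyl both equatorial leads to the 2,3-trans (2R,3R) isomer, and because the addition is reversible through 23 the same isomer should also be the thermodynamic one. The step needs O1 to be the only nucleophile and needs ring closure to outrun hydrogen shift from C3 in 23; the first is secured by the MOM ethers on O5 and O7 and by the strain of the epoxide that the C3 hydroxyl would give, the second by the intramolecular six-membered closure of a phenoxide already held next to C4. No external oxidant or reductant is involved, so the oxidation level put in at step 13 is returned as the free 2′,5′-dihydroxyphenyl group.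

Step 15
Reactants: 24 (2R,3R)-2-(2,5-dihydroxyphenyl)-3-hydroxy-6-methoxy-5,7-bis(methoxymethoxy)-8-(3-methylbut-2-en-1-yl)chroman-4-one
Product: 25 (2R,3R)-2-(2,5-dihydroxyphenyl)-3,5,7-trihydroxy-6-methoxy-8-(3-methylbut-2-en-1-yl)chroman-4-one (CNP0287732.1)
Conditions: 3 M aq. HCl, MeOH, 45 °C, argon
Reagents that add atoms: none
Why: Acid-catalysed methanolysis of the two aryl MOM acetals (transacetalisation to dimethoxymethane) frees the C5 and C7 phenols under conditions in common use for prenylated flavonoids and touches neither stereocentre.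

Compound list

1 | methyl 3,5-dihydroxy-4-methoxybenzoate | COC(=O)c1cc(O)c(OC)c(O)c1 | starting material
2 | methyl 4-methoxy-3,5-bis(methoxymethoxy)benzoate | COC(=O)c1cc(OCOC)c(OC)c(OCOC)c1 | intermediate
3 | [4-methoxy-3,5-bis(methoxymethoxy)phenyl]methanol | OCc1cc(OCOC)c(OC)c(OCOC)c1 | intermediate
4 | 4-methoxy-3,5-bis(methoxymethoxy)benzaldehyde | O=Cc1cc(OCOC)c(OC)c(OCOC)c1 | intermediate
5 | 4-methoxy-3,5-bis(methoxymethoxy)phenyl formate (formed in the flask) | O=COc1cc(OCOC)c(OC)c(OCOC)c1 | intermediate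
6 | 4-methoxy-3,5-bis(methoxymethoxy)phenol | Oc1cc(OCOC)c(OC)c(OCOC)c1 | intermediate
7 | 2-[4-methoxy-3,5-bis(methoxymethoxy)phenoxy]oxane (racemic at the acetal carbon) | COCOc1cc(OC2CCCCO2)cc(OCOC)c1OC | intermediate
8 | prenyl bromide (1-bromo-3-methylbut-2-ene) | CC(C)=CCBr | starting material
9 | [5-methoxy-4,6-bis(methoxymethoxy)-2-(oxan-2-yloxy)phenyl]lithium (formed in the flask) | COCOc1cc(OC2CCCCO2)c([Li])c(OCOC)c1OC | intermediate
10 | 2-[4-methoxy-3,5-bis(methoxymethoxy)-2-(3-methylbut-2-en-1-yl)phenoxy]oxane (racemic at the acetal carbon) | COCOc1cc(OC2CCCCO2)c(CC=C(C)C)c(OCOC)c1OC | intermediate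
11 | bromohydroquinone (2-bromobenzene-1,4-diol) | Oc1ccc(O)c(Br)c1 | starting material
12 | 2-bromo-1,4-bis(tert-butyldimethylsilyloxy)benzene | CC(C)(C)[Si](C)(C)Oc1ccc(O[Si](C)(C)C(C)(C)C)c(Br)c1 | intermediate
13 | methyl (R)-glycidate (methyl (2R)-oxirane-2-carboxylate) | COC(=O)[C@H]1CO1 | starting material
14 | [2,5-bis(tert-butyldimethylsilyloxy)phenyl]magnesium bromide (formed in the flask) | CC(C)(C)[Si](C)(C)Oc1ccc(O[Si](C)(C)C(C)(C)C)c([Mg]Br)c1 | intermediate
15 | methyl (2R)-3-[2,5-bis(tert-butyldimethylsilyloxy)phenyl]-2-hydroxypropanoate | COC(=O)[C@H](O)Cc1cc(O[Si](C)(C)C(C)(C)C)ccc1O[Si](C)(C)C(C)(C)C | intermediate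
16 | methyl (2R)-2-(tert-butyldimethylsilyloxy)-3-[2,5-bis(tert-butyldimethylsilyloxy)phenyl]propanoate | COC(=O)[C@H](O[Si](C)(C)C(C)(C)C)Cc1cc(O[Si](C)(C)C(C)(C)C)ccc1O[Si](C)(C)C(C)(C)C | intermediate
17 | (2R)-2-(tert-butyldimethylsilyloxy)-3-[2,5-bis(tert-butyldimethylsilyloxy)phenyl]-N-methoxy-N-methylpropanamide | CON(C)C(=O)[C@H](O[Si](C)(C)C(C)(C)C)Cc1cc(O[Si](C)(C)C(C)(C)C)ccc1O[Si](C)(C)C(C)(C)C | intermediate
18 | [3-methoxy-2,4-bis(methoxymethoxy)-5-(3-methylbut-2-en-1-yl)-6-(oxan-2-yloxy)phenyl]lithium (formed in the flask) | COCOc1c([Li])c(OC2CCCCO2)c(CC=C(C)C)c(OCOC)c1OC | intermediate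
19 | (2R)-2-(tert-butyldimethylsilyloxy)-3-[2,5-bis(tert-butyldimethylsilyloxy)phenyl]-1-[3-methoxy-2,4-bis(methoxymethoxy)-5-(3-methylbut-2-en-1-yl)-6-(oxan-2-yloxy)phenyl]propan-1-one (formed in the flask, acetal epimers) | COc1c(OCOC)c(CC=C(C)C)c(OC2CCCCO2)c(c1OCOC)C(=O)[C@H](O[Si](C)(C)C(C)(C)C)Cc1cc(O[Si](C)(C)C(C)(C)C)ccc1O[Si](C)(C)C(C)(C)C | intermediate
20 | (2R)-2-(tert-butyldimethylsilyloxy)-3-[2,5-bis(tert-butyldimethylsilyloxy)phenyl]-1-[2-hydroxy-5-methoxy-4,6-bis(methoxymethoxy)-3-(3-methylbut-2-en-1-yl)phenyl]propan-1-one | COc1c(OCOC)c(CC=C(C)C)c(O)c(c1OCOC)C(=O)[C@H](O[Si](C)(C)C(C)(C)C)Cc1cc(O[Si](C)(C)C(C)(C)C)ccc1O[Si](C)(C)C(C)(C)C | intermediate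
21 | (2R)-3-(2,5-dihydroxyphenyl)-2-hydroxy-1-[2-hydroxy-5-methoxy-4,6-bis(methoxymethoxy)-3-(3-methylbut-2-en-1-yl)phenyl]propan-1-one | COc1c(OCOC)c(CC=C(C)C)c(O)c(c1OCOC)C(=O)[C@H](O)Cc1cc(O)ccc1O | intermediate
22 | 2-{(2R)-2-hydroxy-3-[2-hydroxy-5-methoxy-4,6-bis(methoxymethoxy)-3-(3-methylbut-2-en-1-yl)phenyl]-3-oxopropyl}cyclohexa-2,5-diene-1,4-dione (key-step precursor) | COc1c(OCOC)c(CC=C(C)C)c(O)c(c1OCOC)C(=O)[C@H](O)CC1=CC(=O)C=CC1=O | intermediate
23 | 4-hydroxy-6-{(2R)-2-hydroxy-3-[2-hydroxy-5-methoxy-4,6-bis(methoxymethoxy)-3-(3-methylbut-2-en-1-yl)phenyl]-3-oxopropylidene}cyclohexa-2,4-dien-1-one (o-quinone methide, formed in the flask) | COc1c(OCOC)c(CC=C(C)C)c(O)c(c1OCOC)C(=O)[C@H](O)C=C1C=C(O)C=CC1=O | intermediate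
24 | (2R,3R)-2-(2,5-dihydroxyphenyl)-3-hydroxy-6-methoxy-5,7-bis(methoxymethoxy)-8-(3-methylbut-2-en-1-yl)chroman-4-one (key-step product) | COc1c(OCOC)c(CC=C(C)C)c2c(c1OCOC)C(=O)[C@H](O)[C@@H](c1cc(O)ccc1O)O2 | intermediate
25 | (2R,3R)-2-(2,5-dihydroxyphenyl)-3,5,7-trihydroxy-6-methoxy-8-(3-methylbut-2-en-1-yl)chroman-4-one (CNP0287732.1) | COc1c(O)c(CC=C(C)C)c2c(c1O)C(=O)[C@H](O)[C@@H](c1cc(O)ccc1O)O2 | target

Total step count: 15
Longest linear sequence: 11 steps (steps 1–6 and 11–15); steps 7–10 form the convergent ring B branch.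

Steps most likely to fail

1. Step 14.
- **What may go wrong:** Hydrogen shift from C3 within the quinone methide (an internal redox that would lead to the 1,2-dione) could compete with ring closure. Base could epimerise C3. Electron exchange between unreacted quinone and product hydroquinone could stall the conversion.
- **Fallback:** Ring C would be closed by the established epoxy-chalcone route, setting out from 10.
  - Lithiation as in step 11 and acylation with N-methoxy-N-methylacetamide should give 1-[3-methoxy-2,4-bis(methoxymethoxy)-5-(3-methylbut-2-en-1-yl)-6-(oxan-2-yloxy)phenyl]ethan-1-one F1.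
  - Claisen–Schmidt condensation (KOH, EtOH, rt) with 2,5-bis(methoxymethoxy)benzaldehyde F2, itself made from commercial 2,5-dihydroxybenzaldehyde with MOMCl and i-Pr2NEt, should give the (E)-chalcone (2E)-3-[2,5-bis(methoxymethoxy)phenyl]-1-[3-methoxy-2,4-bis(methoxymethoxy)-5-(3-methylbut-2-en-1-yl)-6-(oxan-2-yloxy)phenyl]prop-2-en-1-one F3.
  - Juliá–Colonna epoxidation (poly-L-leucine, urea–H2O2, DBU, THF) is a nucleophilic epoxidation that attacks only the enone and leaves the prenyl alkene; it should deliver the (2R,3S)-epoxy ketone [(2R,3S)-3-[2,5-bis(methoxymethoxy)phenyl]oxiran-2-yl][3-methoxy-2,4-bis(methoxymethoxy)-5-(3-methylbut-2-en-1-yl)-6-(oxan-2-yloxy)phenyl]methanone F4.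
  - PPTS in MeOH followed by catalytic p-TsOH in CH2Cl2 would remove the THP group and let the freed C8a phenol open the epoxide at the benzylic carbon with inversion (6-endo), giving (2R,3R)-2-[2,5-bis(methoxymethoxy)phenyl]-3-hydroxy-6-methoxy-5,7-bis(methoxymethoxy)-8-(3-methylbut-2-en-1-yl)chroman-4-one F5.
  - 3 M HCl in MeOH at 45 °C then removes the four MOM groups, and the sequence comes back to the route at the target 25.

2. Step 11.
- **What may go wrong:** Addition of the doubly ortho-substituted aryllithium to the amide may be sluggish, so that deprotonation of the amide and its fragmentation take over.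
- **Fallback:** The fallback sets out from 16 and swaps the acyl donor for an aldehyde.
  - DIBAL-H (CH2Cl2, −78 °C) should give (2R)-2-(tert-butyldimethylsilyloxy)-3-[2,5-bis(tert-butyldimethylsilyloxy)phenyl]propanal F6.
  - Addition of aryllithium 18 (THF, −78 °C) should give, as a mixture of carbinol epimers, (2R)-2-(tert-butyldimethylsilyloxy)-3-[2,5-bis(tert-butyldimethylsilyloxy)phenyl]-1-[3-methoxy-2,4-bis(methoxymethoxy)-5-(3-methylbut-2-en-1-yl)-6-(oxan-2-yloxy)phenyl]propan-1-ol F7.
  - Dess–Martin periodinane with NaHCO3 in CH2Cl2 oxidises F7 to ketone 19, where the route is rejoined; PPTS in MeOH then gives 20 as in step 11.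

3. Step 15.
- **What may go wrong:** Under protic acid the C8 prenyl group may cyclise onto the freed C7 hydroxyl, and C2 may ionise.
- **Fallback:** The fallback sets out from 24 and replaces solvolysis by acetal-to-silyl exchange.
  - TMSOTf with 2,2′-bipyridyl in MeCN at 0 °C converts aryl MOM ethers into aryl trimethylsilyl ethers under non-protic conditions and silylates the free hydroxyls at the same time; it should give (2R,3R)-6-methoxy-8-(3-methylbut-2-en-1-yl)-3,5,7-tris(trimethylsilyloxy)-2-[2,5-bis(trimethylsilyloxy)phenyl]chroman-4-one F8.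
  - Hydrolysis of F8 with aqueous citric acid in THF at rt returns to the route at the target 25.

Further compounds

F1 | step 14 | 1-[3-methoxy-2,4-bis(methoxymethoxy)-5-(3-methylbut-2-en-1-yl)-6-(oxan-2-yloxy)phenyl]ethan-1-one | COc1c(OCOC)c(CC=C(C)C)c(OC2CCCCO2)c(c1OCOC)C(C)=O
F2 | step 14 | 2,5-bis(methoxymethoxy)benzaldehyde | COCOc1ccc(OCOC)c(C=O)c1
F3 | step 14 | (2E)-3-[2,5-bis(methoxymethoxy)phenyl]-1-[3-methoxy-2,4-bis(methoxymethoxy)-5-(3-methylbut-2-en-1-yl)-6-(oxan-2-yloxy)phenyl]prop-2-en-1-one | COc1c(OCOC)c(CC=C(C)C)c(OC2CCCCO2)c(c1OCOC)C(=O)/C=C/c1cc(OCOC)ccc1OCOC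
F4 | step 14 | [(2R,3S)-3-[2,5-bis(methoxymethoxy)phenyl]oxiran-2-yl][3-methoxy-2,4-bis(methoxymethoxy)-5-(3-methylbut-2-en-1-yl)-6-(oxan-2-yloxy)phenyl]methanone | COc1c(OCOC)c(CC=C(C)C)c(OC2CCCCO2)c(c1OCOC)C(=O)[C@@H]1O[C@H]1c1cc(OCOC)ccc1OCOC
F5 | step 14 | (2R,3R)-2-[2,5-bis(methoxymethoxy)phenyl]-3-hydroxy-6-methoxy-5,7-bis(methoxymethoxy)-8-(3-methylbut-2-en-1-yl)chroman-4-one | COc1c(OCOC)c(CC=C(C)C)c2c(c1OCOC)C(=O)[C@H](O)[C@@H](c1cc(OCOC)ccc1OCOC)O2
F6 | step 11 | (2R)-2-(tert-butyldimethylsilyloxy)-3-[2,5-bis(tert-butyldimethylsilyloxy)phenyl]propanal | O=C[C@H](O[Si](C)(C)C(C)(C)C)Cc1cc(O[Si](C)(C)C(C)(C)C)ccc1O[Si](C)(C)C(C)(C)C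
F7 | step 11 | (2R)-2-(tert-butyldimethylsilyloxy)-3-[2,5-bis(tert-butyldimethylsilyloxy)phenyl]-1-[3-methoxy-2,4-bis(methoxymethoxy)-5-(3-methylbut-2-en-1-yl)-6-(oxan-2-yloxy)phenyl]propan-1-ol | COc1c(OCOC)c(CC=C(C)C)c(OC2CCCCO2)c(c1OCOC)C(O)[C@H](O[Si](C)(C)C(C)(C)C)Cc1cc(O[Si](C)(C)C(C)(C)C)ccc1O[Si](C)(C)C(C)(C)C
F8 | step 15 | (2R,3R)-6-methoxy-8-(3-methylbut-2-en-1-yl)-3,5,7-tris(trimethylsilyloxy)-2-[2,5-bis(trimethylsilyloxy)phenyl]chroman-4-one | COc1c(O[Si](C)(C)C)c(CC=C(C)C)c2c(c1O[Si](C)(C)C)C(=O)[C@H](O[Si](C)(C)C)[C@@H](c1cc(O[Si](C)(C)C)ccc1O[Si](C)(C)C)O2
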